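**Strategy**

Everything rests on cutting both aryl–CH2 bonds of the vicinal prenyl pair on C5 and C6 of ring B, the ring that carries the propyl tether on C1 and the catechol oxygens on C3 and C4. Because C5 and C6 adjoin that catechol, C5 is drawn from the third oxygen of a gallate (as a triflate) and C6 from the neighbouring carbon (as a bromide). One twofold Negishi coupling with prenylzinc bromide then installs both linear prenyl groups on the finished 1,3-diarylpropane. Its precursor is the tris-silylated diarylpropane with C6 bromide and C5 triflate, built by a Wittig union of a gallate-derived aldehyde with a ring A phosphonium salt and diimide reduction.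

Key step: step 16

Remark: in step 16 the C6 bromide is assumed to enter the catalytic cycle before the C5 triflate; the reverse order would end at the same product.

Abbreviations: TBS = tert-butyldimethylsilyl; Tf = trifluoromethanesulfonyl; NBS = N-bromosuccinimide; 9-BBN = 9-borabicyclo[3.3.1]nonane; CPhos = 2-dicyclohexylphosphino-2',6'-bis(dimethylamino)biphenyl. Ring B is numbered from the tether carbon (C1, the former gallate carboxyl carbon).

**Route**

Step 1
Reactants: 1 methyl gallate
Product: 2 methyl 7-hydroxy-2,2-diphenyl-1,3-benzodioxole-5-carboxylate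
Conditions: Ph2CCl2 (1.2 equiv), neat, 180 °C, short heating
Reagents that add atoms: dichlorodiphenylmethane, ClC(Cl)(c1ccccc1)c1ccccc1
Why: Ketalisation of a catechol with a gem-dichloride, in which only two adjacent hydroxyls can close the five-membered dioxole and, the outer oxygens of the gallate being equivalent, every closure gives the same 3,4-ketal with one phenol left free.

Step 2
Reactants: 2 methyl 7-hydroxy-2,2-diphenyl-1,3-benzodioxole-5-carboxylate
Product: 3 methyl 6-bromo-7-hydroxy-2,2-diphenyl-1,3-benzodioxole-5-carboxylate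
Conditions: NBS (1.0 equiv), i-Pr2NH (10 mol%), CH2Cl2, 0 °C to rt
Reagents that add atoms: N-bromosuccinimide, BrN1C(=O)CCC1=O
Why: Electrophilic aromatic bromination under the amine-catalysed ortho-directing protocol for phenols, where hydrogen-bonded delivery of bromine and the para relationship to the C3 ketal oxygen both point to C6, whereas C2 lies ortho to a dioxole oxygen, a position that benzodioxoles substitute reluctantly.

Step 3
Reactants: 3 methyl 6-bromo-7-hydroxy-2,2-diphenyl-1,3-benzodioxole-5-carboxylate
Product: 4 methyl 6-bromo-2,2-diphenyl-7-(trifluoromethanesulfonyloxy)-1,3-benzodioxole-5-carboxylate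
Conditions: Tf2O (1.2 equiv), pyridine, CH2Cl2, 0 °C
Reagents that add atoms: triflic anhydride, FC(F)(F)S(=O)(=O)OS(=O)(=O)C(F)(F)F
Why: O-Sulfonylation of a phenol with triflic anhydride and pyridine, which should be clean because the phenol is acidified by the ortho bromine and is the only nucleophile in the molecule.

Step 4
Reactants: 4 methyl 6-bromo-2,2-diphenyl-7-(trifluoromethanesulfonyloxy)-1,3-benzodioxole-5-carboxylate
Product: 5 methyl 2-bromo-4,5-dihydroxy-3-(trifluoromethanesulfonyloxy)benzoate
Conditions: CF3CO2H/H2O (10:1), CH2Cl2, rt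
Reagents that add atoms: none
Why: Acid hydrolysis of the diphenylmethylene ketal through a benzhydryl-type oxocarbenium ion, under conditions to which aryl triflate, aryl bromide and methyl ester are inert.

Step 5
Reactants: 5 methyl 2-bromo-4,5-dihydroxy-3-(trifluoromethanesulfonyloxy)benzoate
Product: 6 methyl 2-bromo-4,5-bis(tert-butyldimethylsilyloxy)-3-(trifluoromethanesulfonyloxy)benzoate
Conditions: TBSCl (3 equiv), imidazole (5 equiv), DMF, rt
Reagents that add atoms: tert-butyldimethylsilyl chloride, CC(C)(C)[Si](C)(C)Cl
Why: Imidazole-promoted silyl ether formation, a reaction that persilylates gallates including their flanked central oxygen, so both catechol oxygens should be capped while the weak base spares the triflate.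

Step 6
Reactants: 6 methyl 2-bromo-4,5-bis(tert-butyldimethylsilyloxy)-3-(trifluoromethanesulfonyloxy)benzoate
Product: 7 [2-bromo-4,5-bis(tert-butyldimethylsilyloxy)-3-(trifluoromethanesulfonyloxy)phenyl]methanol
Conditions: i-Bu2AlH (2.5 equiv), CH2Cl2, −78 °C; aq. KNaC4H4O6 work-up
Reagents that add atoms: none
Why: Hydride reduction of the ester to the primary alcohol with i-Bu2AlH, to which aryl bromide, aryl triflate and aryl silyl ethers are inert at low temperature.

Step 7
Reactants: 7 [2-bromo-4,5-bis(tert-butyldimethylsilyloxy)-3-(trifluoromethanesulfonyloxy)phenyl]methanol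
Product: 8 2-bromo-4,5-bis(tert-butyldimethylsilyloxy)-3-(trifluoromethanesulfonyloxy)benzaldehyde
Conditions: Dess–Martin periodinane (1.2 equiv), CH2Cl2, rt
Reagents that add atoms: none
Why: Dess–Martin oxidation of the benzylic alcohol stops at the aldehyde under near-neutral conditions that tolerate the silyl ethers and the triflate.

Step 8
Reactants: 9 4-hydroxy-2-methoxybenzaldehyde
Product: 10 4-(tert-butyldimethylsilyloxy)-2-methoxybenzaldehyde
Conditions: TBSCl (1.2 equiv), imidazole (2 equiv), CH2Cl2, rt
Reagents that add atoms: tert-butyldimethylsilyl chloride, CC(C)(C)[Si](C)(C)Cl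
Why: Silyl ether formation on the only hydroxyl masks the acidic phenol before ylide and borane chemistry.

Step 9
Reactants: 10 4-(tert-butyldimethylsilyloxy)-2-methoxybenzaldehyde
Product: 11 4-(tert-butyldimethylsilyloxy)-2-methoxystyrene
Conditions: Ph3PCH3Br (1.3 equiv), KOtBu (1.2 equiv), THF, 0 °C to rt
Reagents that add atoms: methyltriphenylphosphonium bromide, C[P+](c1ccccc1)(c1ccccc1)c1ccccc1.[Br-]
Why: Wittig methylenation of a non-enolisable aromatic aldehyde, run with the salt in slight excess over the base so that no free alkoxide attacks the aryl silyl ether.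

Step 10
Reactants: 11 4-(tert-butyldimethylsilyloxy)-2-methoxystyrene
Product: 13 2-[4-(tert-butyldimethylsilyloxy)-2-methoxyphenyl]ethanol, via B-alkyl-9-BBN adduct 12 (not isolated)
Conditions: 9-BBN (1.3 equiv), THF, 0 °C to rt; then NaBO3·4H2O, H2O, rt
Reagents that add atoms: 9-borabicyclo[3.3.1]nonane, B1C2CCCC1CCC2; sodium perborate tetrahydrate (NaBO3·4H2O), [Na+].[Na+].O[B-]1(O)OO[B-](O)(O)OO1
Why: Hydroboration–oxidation, in which the bulky dialkylborane places boron on the terminal carbon of the styrene (anti-Markovnikov) and mildly basic perborate turns the C–B bond into C–OH without cleaving the aryl silyl ether.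

Step 11
Reactants: 13 2-[4-(tert-butyldimethylsilyloxy)-2-methoxyphenyl]ethanol
Product: 14 4-(tert-butyldimethylsilyloxy)-1-(2-iodoethyl)-2-methoxybenzene
Conditions: I2 (1.2 equiv), PPh3 (1.2 equiv), imidazole (1.5 equiv), CH2Cl2, 0 °C to rt
Reagents that add atoms: iodine, II
Why: Appel-type iodination, in which the alcohol is activated as an alkoxyphosphonium ion and displaced by iodide at the unhindered primary carbon.

Step 12
Reactants: 14 4-(tert-butyldimethylsilyloxy)-1-(2-iodoethyl)-2-methoxybenzene
Product: 15 {2-[4-(tert-butyldimethylsilyloxy)-2-methoxyphenyl]ethyl}triphenylphosphonium iodide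
Conditions: PPh3 (1.5 equiv), MeCN, reflux
Reagents that add atoms: triphenylphosphine, c1ccc(cc1)P(c1ccccc1)c1ccccc1
Why: SN2 quaternisation of triphenylphosphine by the primary iodide, giving a salt that should be purified by precipitation.

Step 13
Reactants: 15 {2-[4-(tert-butyldimethylsilyloxy)-2-methoxyphenyl]ethyl}triphenylphosphonium iodide; 8 2-bromo-4,5-bis(tert-butyldimethylsilyloxy)-3-(trifluoromethanesulfonyloxy)benzaldehyde
Product: 17 (Z)-1-[2-bromo-4,5-bis(tert-butyldimethylsilyloxy)-3-(trifluoromethanesulfonyloxy)phenyl]-3-[4-(tert-butyldimethylsilyloxy)-2-methoxyphenyl]prop-1-ene, via ring A phosphonium ylide 16 (not isolated)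
Conditions: 15 (1.2 equiv), NaN(SiMe3)2 (1.1 equiv), THF, −78 to 0 °C; then 8, −78 °C to rt
Reagents that add atoms: none
Why: Wittig olefination of the non-enolisable aldehyde with a non-stabilised ylide closes the three-carbon chain, expected mainly as the Z alkene (either geometry serves), at temperatures at which the ylide leaves bromide, triflate and silyl ethers alone.

Step 14
Reactants: 17 (Z)-1-[2-bromo-4,5-bis(tert-butyldimethylsilyloxy)-3-(trifluoromethanesulfonyloxy)phenyl]-3-[4-(tert-butyldimethylsilyloxy)-2-methoxyphenyl]prop-1-ene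
Product: 18 1-[2-bromo-4,5-bis(tert-butyldimethylsilyloxy)-3-(trifluoromethanesulfonyloxy)phenyl]-3-[4-(tert-butyldimethylsilyloxy)-2-methoxyphenyl]propane (ring B: C6 bromide, C5 triflate)
Conditions: 2-nitrobenzenesulfonyl hydrazide (excess, in portions), Et3N, CH2Cl2, rt
Reagents that add atoms: none
Why: Diimide reduction transfers two hydrogens to the C=C bond in a concerted syn fashion and, unlike hydrogenation over palladium, cannot cleave the C–Br and C–OTf bonds needed in step 16.

Step 15
Reactants: 19 prenyl bromide (1-bromo-3-methylbut-2-ene)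
Product: 20 prenylzinc bromide, (3-methylbut-2-enyl)zinc bromide, as a titrated THF solution
Conditions: Zn dust (activated with BrCH2CH2Br and Me3SiCl), LiCl, THF, 0 °C, slow addition
Reagents that add atoms: zinc, [Zn]
Why: Direct oxidative insertion of zinc metal into the allylic C–Br bond, with LiCl keeping the reagent in solution and low temperature limiting Wurtz-type homocoupling.

Step 16
Reactants: 18 1-[2-bromo-4,5-bis(tert-butyldimethylsilyloxy)-3-(trifluoromethanesulfonyloxy)phenyl]-3-[4-(tert-butyldimethylsilyloxy)-2-methoxyphenyl]propane; 20 prenylzinc bromide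
Product: 22 Kazinol J tris(tert-butyldimethylsilyl) ether, via mono-prenylated C5 triflate 21 (not isolated)
Conditions: 20 (4 equiv), Pd(OAc)2 (5 mol%), CPhos (10 mol%), THF, rt then 40 °C
Reagents that add atoms: none
Why: Pd(OAc)2 is reduced by the organozinc to zerovalent palladium, which with one CPhos ligand inserts into the C6–Br bond and, after the first coupling, into the C5–OTf bond; each arylpalladium species takes a prenyl group from zinc and reductive elimination forms the aryl–CH2 bond. The closest known reaction type is the linear-selective Negishi coupling of prenylzinc halides with aryl bromides and aryl triflates under palladium/biaryl dialkylphosphine catalysis. No ring is closed and no stereocentre is formed. The step needs α-selectivity (normal prenyl, not 1,1-dimethylallyl) at both carbons: the bulky ligand makes reductive elimination from the primary σ-allyl terminus the faster path, and the groups flanking C5 and C6 (the tether on C1, the silyloxy group on C4) further disfavour a quaternary benzylic carbon. It also needs full conversion of two doubly ortho-substituted sites, which the electron-rich monoligated catalyst and the excess of 20 are meant to secure; as both leaving groups are exchanged for the same group, the order of the two oxidative additions does not affect the product.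

Step 17
Reactants: 22 Kazinol J tris(tert-butyldimethylsilyl) ether
Product: 23 Kazinol J
Conditions: Bu4NF (3.3 equiv), AcOH (3.3 equiv), THF, 0 °C, degassed; pH 6 buffer work-up
Reagents that add atoms: none
Why: Fluoride-mediated cleavage of the three aryl silyl ethers, driven by the strong Si–F bond, with acetic acid buffering that avoids both acid-catalysed cyclisation of a prenyl group onto the neighbouring phenol and base-promoted oxidation of the catechol.

**Compound list**

1 | methyl gallate (methyl 3,4,5-trihydroxybenzoate) | COC(=O)c1cc(O)c(O)c(O)c1 | starting material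
2 | methyl 7-hydroxy-2,2-diphenyl-1,3-benzodioxole-5-carboxylate | COC(=O)c1cc(O)c2OC(c3ccccc3)(c3ccccc3)Oc2c1 | intermediate
3 | methyl 6-bromo-7-hydroxy-2,2-diphenyl-1,3-benzodioxole-5-carboxylate | COC(=O)c1cc2OC(c3ccccc3)(c3ccccc3)Oc2c(O)c1Br | intermediate
4 | methyl 6-bromo-2,2-diphenyl-7-(trifluoromethanesulfonyloxy)-1,3-benzodioxole-5-carboxylate | COC(=O)c1cc2OC(c3ccccc3)(c3ccccc3)Oc2c(OS(=O)(=O)C(F)(F)F)c1Br | intermediate
5 | methyl 2-bromo-4,5-dihydroxy-3-(trifluoromethanesulfonyloxy)benzoate | COC(=O)c1cc(O)c(O)c(OS(=O)(=O)C(F)(F)F)c1Br | intermediate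
6 | methyl 2-bromo-4,5-bis(tert-butyldimethylsilyloxy)-3-(trifluoromethanesulfonyloxy)benzoate | COC(=O)c1cc(O[Si](C)(C)C(C)(C)C)c(O[Si](C)(C)C(C)(C)C)c(OS(=O)(=O)C(F)(F)F)c1Br | intermediate
7 | [2-bromo-4,5-bis(tert-butyldimethylsilyloxy)-3-(trifluoromethanesulfonyloxy)phenyl]methanol | OCc1cc(O[Si](C)(C)C(C)(C)C)c(O[Si](C)(C)C(C)(C)C)c(OS(=O)(=O)C(F)(F)F)c1Br | intermediate
8 | 2-bromo-4,5-bis(tert-butyldimethylsilyloxy)-3-(trifluoromethanesulfonyloxy)benzaldehyde | O=Cc1cc(O[Si](C)(C)C(C)(C)C)c(O[Si](C)(C)C(C)(C)C)c(OS(=O)(=O)C(F)(F)F)c1Br | intermediate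
9 | 4-hydroxy-2-methoxybenzaldehyde | COc1cc(O)ccc1C=O | starting material
10 | 4-(tert-butyldimethylsilyloxy)-2-methoxybenzaldehyde | COc1cc(O[Si](C)(C)C(C)(C)C)ccc1C=O | intermediate
11 | 4-(tert-butyldimethylsilyloxy)-2-methoxystyrene | COc1cc(O[Si](C)(C)C(C)(C)C)ccc1C=C | intermediate
12 | 9-{2-[4-(tert-butyldimethylsilyloxy)-2-methoxyphenyl]ethyl}-9-borabicyclo[3.3.1]nonane | COc1cc(O[Si](C)(C)C(C)(C)C)ccc1CCB1C2CCCC1CCC2 | intermediate
13 | 2-[4-(tert-butyldimethylsilyloxy)-2-methoxyphenyl]ethanol | COc1cc(O[Si](C)(C)C(C)(C)C)ccc1CCO | intermediate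
14 | 4-(tert-butyldimethylsilyloxy)-1-(2-iodoethyl)-2-methoxybenzene | COc1cc(O[Si](C)(C)C(C)(C)C)ccc1CCI | intermediate
15 | {2-[4-(tert-butyldimethylsilyloxy)-2-methoxyphenyl]ethyl}triphenylphosphonium iodide | COc1cc(O[Si](C)(C)C(C)(C)C)ccc1CC[P+](c1ccccc1)(c1ccccc1)c1ccccc1.[I-] | intermediate
16 | {2-[4-(tert-butyldimethylsilyloxy)-2-methoxyphenyl]ethylidene}triphenylphosphorane | COc1cc(O[Si](C)(C)C(C)(C)C)ccc1CC=P(c1ccccc1)(c1ccccc1)c1ccccc1 | intermediate
17 | (Z)-1-[2-bromo-4,5-bis(tert-butyldimethylsilyloxy)-3-(trifluoromethanesulfonyloxy)phenyl]-3-[4-(tert-butyldimethylsilyloxy)-2-methoxyphenyl]prop-1-ene | COc1cc(O[Si](C)(C)C(C)(C)C)ccc1C/C=C\c1cc(O[Si](C)(C)C(C)(C)C)c(O[Si](C)(C)C(C)(C)C)c(OS(=O)(=O)C(F)(F)F)c1Br | intermediate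
18 | 1-[2-bromo-4,5-bis(tert-butyldimethylsilyloxy)-3-(trifluoromethanesulfonyloxy)phenyl]-3-[4-(tert-butyldimethylsilyloxy)-2-methoxyphenyl]propane | COc1cc(O[Si](C)(C)C(C)(C)C)ccc1CCCc1cc(O[Si](C)(C)C(C)(C)C)c(O[Si](C)(C)C(C)(C)C)c(OS(=O)(=O)C(F)(F)F)c1Br | intermediate
19 | prenyl bromide (1-bromo-3-methylbut-2-ene) | CC(C)=CCBr | starting material
20 | prenylzinc bromide, (3-methylbut-2-enyl)zinc bromide | CC(C)=CC[Zn]Br | intermediate
21 | 1-[4,5-bis(tert-butyldimethylsilyloxy)-2-(3-methylbut-2-enyl)-3-(trifluoromethanesulfonyloxy)phenyl]-3-[4-(tert-butyldimethylsilyloxy)-2-methoxyphenyl]propane | COc1cc(O[Si](C)(C)C(C)(C)C)ccc1CCCc1cc(O[Si](C)(C)C(C)(C)C)c(O[Si](C)(C)C(C)(C)C)c(OS(=O)(=O)C(F)(F)F)c1CC=C(C)C | intermediate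
22 | Kazinol J tris(tert-butyldimethylsilyl) ether | COc1cc(O[Si](C)(C)C(C)(C)C)ccc1CCCc1cc(O[Si](C)(C)C(C)(C)C)c(O[Si](C)(C)C(C)(C)C)c(CC=C(C)C)c1CC=C(C)C | intermediate
23 | Kazinol J | COc1cc(O)ccc1CCCc1cc(O)c(O)c(CC=C(C)C)c1CC=C(C)C | target

**Step count and risks**

Total step count: 17 (including preparation of the organozinc reagent).
Longest linear sequence: 11 steps (steps 1–7, 13, 14, 16, 17).

Steps most likely to fail:

1. Step 16. The second oxidative addition, at the C5 triflate flanked by a prenyl group and a silyloxy group, may stall. Reductive elimination may also partly take place at the tertiary allyl terminus, giving reverse-prenyl isomers. Fallback: setting out from 18, both leaving groups would be replaced in a double Stille coupling with tributyl(3-methylbut-2-enyl)stannane (Pd(PPh3)4, LiCl, dioxane, reflux). This is a neutral, thermally robust coupling, and transfer from tin with bond formation at the primary allyl carbon is established for aryl bromides and aryl triflates. The product is 22, where the route is rejoined. This path makes no new compound (entry F0).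

2. Step 2. Bromination may go para to the free phenol (at C2) or twice, which would misplace the bromide. Fallback: setting out from 1, bromine would be introduced while the ring is still symmetrical. NBS (1 equiv, MeCN, 0 °C) can give only one monobromide, methyl 2-bromo-3,4,5-trihydroxybenzoate F1, because C2 and C6 are equivalent. Ketalisation of F1 with dichlorodiphenylmethane (neat, 180 °C) should then close on the oxygen pair remote from bromine, since the hydroxyl beside bromine is the most hindered. That leaves exactly this hydroxyl free and returns to the route at 3.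

3. Step 13. The ylide or residual amide base may attack the triflate sulfur or a silyl ether, or addition to the ortho-brominated aldehyde may be sluggish, so that the fragments fail to unite cleanly. Fallback: setting out from 13, a Julia–Kocienski olefination would replace the phosphorus ylide. Mitsunobu reaction with 1-phenyl-1H-tetrazole-5-thiol (PPh3, diisopropyl azodicarboxylate, THF) should give 5-{2-[4-(tert-butyldimethylsilyloxy)-2-methoxyphenyl]ethylsulfanyl}-1-phenyl-1H-tetrazole F2. Oxidation (H2O2, (NH4)6Mo7O24·4H2O, EtOH) should give the corresponding sulfone F3. Adding KN(SiMe3)2 to a mixture of F3 and aldehyde 8 (DME, −60 °C), so that the sulfonyl anion is trapped as it forms, should give the E-configured diarylpropene F4. Reduction of F4 under the conditions of step 14 returns to the route at 18.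

**Further compounds**

F0 | step 16 | none | none
F1 | step 2 | methyl 2-bromo-3,4,5-trihydroxybenzoate | COC(=O)c1cc(O)c(O)c(O)c1Br
F2 | step 13 | 5-{2-[4-(tert-butyldimethylsilyloxy)-2-methoxyphenyl]ethylsulfanyl}-1-phenyl-1H-tetrazole | COc1cc(O[Si](C)(C)C(C)(C)C)ccc1CCSc1nnnn1-c1ccccc1
F3 | step 13 | 5-{2-[4-(tert-butyldimethylsilyloxy)-2-methoxyphenyl]ethylsulfonyl}-1-phenyl-1H-tetrazole | COc1cc(O[Si](C)(C)C(C)(C)C)ccc1CCS(=O)(=O)c1nnnn1-c1ccccc1
F4 | step 13 | (E)-1-[2-bromo-4,5-bis(tert-butyldimethylsilyloxy)-3-(trifluoromethanesulfonyloxy)phenyl]-3-[4-(tert-butyldimethylsilyloxy)-2-methoxyphenyl]prop-1-ene | COc1cc(O[Si](C)(C)C(C)(C)C)ccc1C/C=C/c1cc(O[Si](C)(C)C(C)(C)C)c(O[Si](C)(C)C(C)(C)C)c(OS(=O)(=O)C(F)(F)F)c1Br
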